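(The numbers in the tables stem from a simulated flask for an exercise.)

Before any rate constant goes into a solver, ask which ratio of constants the readings give directly. The single-handed X turns Q into E and Z into G.

| flask | Q | Z | X | J | remark | time |
|---|---|---|---|---|---|---|
| ochre | 0.30 M | 0.30 M | 1.2 M | 80 mM | run made earlier |  |
| blue | 0.30 M | 0.30 M | 1.2 M | 130 mM | run made earlier |  |
| elm | 0.30 M | 0.30 M | 1.20 M | 57 mM |  | 4.0 min |
| alder | 0.30 M | 0.30 M | 1.20 M | 57 mM |  | 12 min |

| run | time / min | E / % | G / % |
|---|---|---|---|
| ochre | 0.250 | 1.6 | 1.2 |
| ochre | 0.417 | 4.4 | 1.1 |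
| ochre | 0.667 | 3.9 | 3.1 |
| ochre | 1.33 | 9.2 | 3.4 |
| ochre | 2.00 | 9.8 | 5.2 |
| ochre | 3.00 | 16.5 | 8.3 |
| blue | 0.500 | 3.1 | 2.0 |
| blue | 1.00 | 6.0 | 3.3 |
| blue | 1.50 | 9.5 | 3.9 |
| blue | 2.00 | 11.4 | 5.8 |
| blue | 2.50 | 11.6 | 6.7 |
| blue | 3.00 | 14.3 | 8.2 |

(standard deviation of a reading: 1 percentage point)

- X is single-handed; Q and Z are mirror images of each other, charged as a racemate, each of them at the stated concentration
- an excess is the difference of the two amounts in percent of their sum
- an excess is below zero if the other one leads
- the handed part of X does not stay in what it makes, so the products of the two hands are mirror images too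

- which of the two ends with the higher excess of E over G in the product ("neither" if they lie within 2 percentage points) (elm / alder / neither)
- excess of E over G in the product at the end, elm
- excess of E over G in the product at the end, alder

X stands at twice the Q and Z together, so X is not the limiting reagent, and I treat each hand as pseudo-first-order, which makes its fall straight in decadic logarithms. The share of Q left is one minus twice E, and likewise for Z with G. Blue, with 130 mM of J, is no faster than ochre, with 80 mM: its E at 3.00 min is 14.3% against 16.5%. So I pool the last readings and assume elm and alder, with less J than either, run alike. Q runs down at 0.0534 min⁻¹ in decades, faster than Z at 0.0261 min⁻¹. Their quotient, 2.04, is the selectivity factor s, the decades of cQ lost per decade of cZ lost, a reading with their scatter.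

With a and b the shares of Q and Z left, b is a to the power one over s, and the excess is b minus a over the two consumed shares summed. Turn the question round: what must be true for alder to come within 2 percentage points of elm? At the steady rate elm keeps 61.2% of Q, and the excess is 29.0%. With half of Q left it is 27.0%, a gap of 2 points. So on this reckoning alder would have to stop at 0.301 decades, reached after 5.64 min. The steady rate instead carries it to 0.640 decades and an excess of 20.0%.

The forecast says elm, with 28% and 21% against my 29.0% and 20.0%, on the ground that the excess “falls with conversion as the faster enantiomer depletes”.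

The flask gives elm: elm 26.1%, alder 19.4%.

    2 L ⇌ D, settled at all times (K = 14.0 L mol⁻¹)
    X + Z → G (k = 0.0580 L mol⁻¹ min⁻¹)
    J → L (k = 0.210 min⁻¹)
    Q + L ⇌ Z + L, rate k4*[L]*[Q] forward; the back reaction follows from the equilibrium constant (k = 0.210 L mol⁻¹ min⁻¹)
    X + Q → E (k = 0.110 L mol⁻¹ min⁻¹)

From alder's 28% of Q left, the rule gives 53.6% of Z, and alder holds 50%. The neighbour is elm read at 15 min: the steady rate gives 0.801 decades of Q, so 15.8% of Q and 40.6% of Z left, and an excess of 17.2%. That flask holds 22% of its charged Q and 43% of its charged Z, and its excess stands at 17.6%.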